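**Assumption:** the target SMILES has no stereocentre and no stereoaxis, so the compound is achiral. The "single enantiomer" request therefore needs no stereocontrol.

## Retrosynthetic overview
1. Target 14 comes from benzylic bromide 13 by solvolysis, and 13 comes from tetramethyl ether 12 by BBr3. This unmasks both catechols last.
2. The key disconnection is the central Ar–CH2 bond of 12. It leads to benzoxaborole 6 (ring A, with boron tied to its own CH2O arm) and tosylhydrazone 9 (ring B plus the CH2 carbon). This coupling is the new step.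
3. Compound 6 comes from iodide 4 by I/Mg exchange and borylation, and 4 comes from 5-bromovanillin 1 by methylation, reduction and para-to-OMe iodination.
4. Compound 9 also comes from 1, by a second ring bromination, methylation and hydrazone formation.
5. Both benzene rings are bought and no ring of the target is built. The only rings formed are the temporary oxaborole (step 4) and its six-membered expansion, which is opened again in step 8.

## Route

**Step 1**
Reactants: 1 5-bromovanillin (3-bromo-4-hydroxy-5-methoxybenzaldehyde)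
Product: 2 3-bromo-4,5-dimethoxybenzaldehyde
Conditions: MeI, K2CO3, DMF, rt
Reagents that add atoms: iodomethane, CI
Why: Williamson O-methylation of an acidic phenol, and nothing else in the molecule is alkylated.

**Step 2**
Reactants: 2 3-bromo-4,5-dimethoxybenzaldehyde
Product: 3 (3-bromo-4,5-dimethoxyphenyl)methanol
Conditions: NaBH4, MeOH, 0 °C
Reagents that add atoms: none
Why: Borohydride reduction of an aryl aldehyde, to which the aryl bromide and the ethers are inert.

**Step 3**
Reactants: 3 (3-bromo-4,5-dimethoxyphenyl)methanol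
Product: 4 (3-bromo-2-iodo-4,5-dimethoxyphenyl)methanol
Conditions: I2, CF3CO2Ag, CHCl3, 0 °C to rt, dark
Reagents that add atoms: iodine, II
Why: Electrophilic aromatic iodination goes para to the planar 5-OMe (C2), the same site that 5-bromovanillin brominates, because the 4-OMe is twisted out of conjugation and the methyl of the 5-OMe shields C6; the regiochemistry is confirmed by NOE between ArH and both OMe and CH2.

**Step 4**
Reactants: 4 (3-bromo-2-iodo-4,5-dimethoxyphenyl)methanol
Product: 6 7-bromo-5,6-dimethoxy-1,3-dihydro-2,1-benzoxaborol-1-ol, via bis(chloromagnesio) aryl-alkoxide 5 (not isolated)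
Conditions: iPrMgCl·LiCl (2.2 equiv), THF, −40 °C; B(OiPr)3, −40 °C to rt; 1 M aq HCl
Reagents that add atoms: triisopropyl borate, CC(C)OB(OC(C)C)OC(C)C; water, O
Why: Turbo-Grignard halogen–metal exchange takes C–I far faster than C–Br, the 2-bromoarylmagnesium does not form an aryne at this temperature, and after the borate quench acid closes the B–O–CH2 ring spontaneously.

**Step 5**
Reactants: 1 5-bromovanillin
Product: 7 2,3-dibromo-4-hydroxy-5-methoxybenzaldehyde (5,6-dibromovanillin)
Conditions: Br2, Fe powder (cat.), AcOH, rt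
Reagents that add atoms: bromine, BrBr
Why: Electrophilic aromatic bromination occurs para to the OMe, because the other site activated by the phenol is already brominated.

**Step 6**
Reactants: 7 2,3-dibromo-4-hydroxy-5-methoxybenzaldehyde
Product: 8 2,3-dibromo-4,5-dimethoxybenzaldehyde
Conditions: MeI, K2CO3, DMF, rt
Reagents that add atoms: iodomethane, CI
Why: Williamson O-methylation of the acidic ortho-bromophenol.

**Step 7**
Reactants: 8 2,3-dibromo-4,5-dimethoxybenzaldehyde
Product: 9 (E)-N'-(2,3-dibromo-4,5-dimethoxybenzylidene)-4-methylbenzenesulfonohydrazide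
Conditions: TsNHNH2, MeOH, 60 °C, product filtered off
Reagents that add atoms: p-toluenesulfonyl hydrazide, Cc1ccc(cc1)S(=O)(=O)NN
Why: Hydrazone condensation is driven by crystallisation and gives the E isomer as the less hindered geometry.

**Step 8 (key step, new)**
Reactants: 6 7-bromo-5,6-dimethoxy-1,3-dihydro-2,1-benzoxaborol-1-ol (1.5 equiv); 9 tosylhydrazone
Product: 12 [3-bromo-2-(2,3-dibromo-4,5-dimethoxybenzyl)-4,5-dimethoxyphenyl]methanol, via aryldiazomethane 10 (not isolated), via ring-expanded benzoxaborinine 11 (not isolated)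
Conditions: K2CO3 (3 equiv), dry 1,4-dioxane, 110 °C, 3 h; then H2O (10 equiv), 100 °C, 1 h
Reagents that add atoms: none
Why: Proposed new method: a metal-free, self-tethered reductive coupling that uses a benzoxaborole as the boron partner. Base turns 9 into diazo compound 10 (Bamford–Stevens), whose carbon binds the empty boron orbital of the strained and unusually Lewis-acidic five-membered hemiester. The aryl group then shifts 1,2 from B to C with loss of N2, which forms the Ar–CH bond and relieves strain by 5-to-6 ring expansion to racemic 11. The doubly benzylic C–B bond of 11 is protodeboronated by the added water and base, which erases that stereocentre and frees the CH2OH without any protecting group. All three C–Br bonds survive because no transition metal is present. The closest known reaction type is the reductive coupling of tosylhydrazones with acyclic arylboronic acids, which has not been shown on benzoxaboroles or on a di-ortho-substituted 2-bromoarylboron.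

**Step 9**
Reactants: 12 [3-bromo-2-(2,3-dibromo-4,5-dimethoxybenzyl)-4,5-dimethoxyphenyl]methanol
Product: 13 3-bromo-5-(bromomethyl)-4-(2,3-dibromo-4,5-dihydroxybenzyl)benzene-1,2-diol
Conditions: BBr3 (8 equiv), CH2Cl2, −78 °C to rt; ice-water quench, rapid extraction, used crude
Reagents that add atoms: boron tribromide, BrB(Br)Br
Why: Lewis-acid aryl methyl ether cleavage removes all four methyl groups and predictably converts the electron-rich benzylic alcohol into the bromide, while the ArBr and diarylmethane units are inert.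

**Step 10**
Reactants: 13 3-bromo-5-(bromomethyl)-4-(2,3-dibromo-4,5-dihydroxybenzyl)benzene-1,2-diol
Product: 14 3-bromo-4-(2,3-dibromo-4,5-dihydroxybenzyl)-5-(hydroxymethyl)benzene-1,2-diol (target)
Conditions: acetone/H2O 1:1, 0.01 M, Ar, rt to 40 °C; no alcohol solvents at any stage
Reagents that add atoms: water, O
Why: SN1-type solvolysis of a para-hydroxybenzyl bromide is strongly assisted by the para OH, and the large excess of water at high dilution outcompetes self-alkylation.

## Compound list
1 | 5-bromovanillin | O=Cc1cc(OC)c(O)c(Br)c1 | starting material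
2 | 3-bromo-4,5-dimethoxybenzaldehyde | O=Cc1cc(OC)c(OC)c(Br)c1 | intermediate
3 | (3-bromo-4,5-dimethoxyphenyl)methanol | OCc1cc(OC)c(OC)c(Br)c1 | intermediate
4 | (3-bromo-2-iodo-4,5-dimethoxyphenyl)methanol | OCc1cc(OC)c(OC)c(Br)c1I | intermediate
5 | bis(chloromagnesio) aryl-alkoxide from 4 (not isolated) | Cl[Mg]OCc1cc(OC)c(OC)c(Br)c1[Mg]Cl | intermediate
6 | 7-bromo-5,6-dimethoxy-1,3-dihydro-2,1-benzoxaborol-1-ol | OB1OCc2cc(OC)c(OC)c(Br)c21 | intermediate
7 | 2,3-dibromo-4-hydroxy-5-methoxybenzaldehyde | O=Cc1cc(OC)c(O)c(Br)c1Br | intermediate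
8 | 2,3-dibromo-4,5-dimethoxybenzaldehyde | O=Cc1cc(OC)c(OC)c(Br)c1Br | intermediate
9 | (E)-tosylhydrazone of 8 | Cc1ccc(cc1)S(=O)(=O)N/N=C/c1cc(OC)c(OC)c(Br)c1Br | intermediate
10 | 2,3-dibromo-1-(diazomethyl)-4,5-dimethoxybenzene (not isolated) | [N-]=[N+]=Cc1cc(OC)c(OC)c(Br)c1Br | intermediate
11 | 5-bromo-4-(2,3-dibromo-4,5-dimethoxyphenyl)-6,7-dimethoxy-1,4-dihydro-3H-2,3-benzoxaborinin-3-ol (racemic, not isolated) | OB1OCc2cc(OC)c(OC)c(Br)c2C1c1cc(OC)c(OC)c(Br)c1Br | intermediate
12 | [3-bromo-2-(2,3-dibromo-4,5-dimethoxybenzyl)-4,5-dimethoxyphenyl]methanol | OCc1cc(OC)c(OC)c(Br)c1Cc1cc(OC)c(OC)c(Br)c1Br | intermediate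
13 | 3-bromo-5-(bromomethyl)-4-(2,3-dibromo-4,5-dihydroxybenzyl)benzene-1,2-diol | BrCc1cc(O)c(O)c(Br)c1Cc1cc(O)c(O)c(Br)c1Br | intermediate
14 | 3-bromo-4-(2,3-dibromo-4,5-dihydroxybenzyl)-5-(hydroxymethyl)benzene-1,2-diol | OCc1cc(O)c(O)c(Br)c1Cc1cc(O)c(O)c(Br)c1Br | target

## Step count
- **Total steps:** 10.
- **Longest linear sequence:** 7 steps (1 → 2 → 3 → 4 → 6 → 12 → 13 → 14).

## Three steps most likely to fail

**Step 8 (proposed new step).**
- Risks: protodeboronation of the hindered benzoxaborole before coupling, blocking of boron as its anion, and azine or stilbene formation from 10.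
- Fallback (known chemistry): it sets out from 4 and 8 and comes back at 12.
- Iodide 4 is converted to 5 as in step 4, and 5 is added to aldehyde 8 (THF, −40 °C to 0 °C, LaCl3·2LiCl). This gives racemic [3-bromo-2-[(2,3-dibromo-4,5-dimethoxyphenyl)(hydroxy)methyl]-4,5-dimethoxyphenyl]methanol F1.
- Treatment with TFA/Et3SiH in CH2Cl2 first dehydrates the diol to racemic 7-bromo-1-(2,3-dibromo-4,5-dimethoxyphenyl)-5,6-dimethoxy-1,3-dihydroisobenzofuran F2.
- The doubly benzylic C–O bond of this phthalan ionises selectively and is reduced by ionic hydrogenation, giving 12.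

**Step 4.**
- Risks: aryne formation from the 2-bromoarylmagnesium, and sluggish borylation at the di-ortho-substituted carbon.
- Fallback: it sets out from 4 and comes back at 6.
- Pd-catalysed Miyaura borylation, selective for C–I over C–Br (B2pin2, PdCl2(dppf), KOAc, dioxane, 80 °C), gives [3-bromo-4,5-dimethoxy-2-(4,4,5,5-tetramethyl-1,3,2-dioxaborolan-2-yl)phenyl]methanol F3.
- Aqueous HCl/THF then exchanges pinacol for the neighbouring CH2OH to give 6.

**Step 9 (together with step 10).**
- Risk: the very reactive para-hydroxybenzyl bromide 13 can oligomerise by self-alkylation.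
- Fallback: it sets out from 12 and comes back at 14, and never passes through a benzylic halide.
- MnO2 (CH2Cl2, rt) oxidises 12 to 3-bromo-2-(2,3-dibromo-4,5-dimethoxybenzyl)-4,5-dimethoxybenzaldehyde F4.
- BBr3 (CH2Cl2, −78 °C to rt) demethylates it to 3-bromo-2-(2,3-dibromo-4,5-dihydroxybenzyl)-4,5-dihydroxybenzaldehyde F5, and the aldehyde survives.
- NaBH4 in THF/H2O at 0 °C then reduces the aldehyde to 14.

## Further compounds
F1 | step 8 | [3-bromo-2-[(2,3-dibromo-4,5-dimethoxyphenyl)(hydroxy)methyl]-4,5-dimethoxyphenyl]methanol (racemic) | OCc1cc(OC)c(OC)c(Br)c1C(O)c1cc(OC)c(OC)c(Br)c1Br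
F2 | step 8 | 7-bromo-1-(2,3-dibromo-4,5-dimethoxyphenyl)-5,6-dimethoxy-1,3-dihydroisobenzofuran (racemic) | C1OC(c2cc(OC)c(OC)c(Br)c2Br)c2c(Br)c(OC)c(OC)cc12
F3 | step 4 | [3-bromo-4,5-dimethoxy-2-(4,4,5,5-tetramethyl-1,3,2-dioxaborolan-2-yl)phenyl]methanol | OCc1cc(OC)c(OC)c(Br)c1B1OC(C)(C)C(C)(C)O1
F4 | step 9 | 3-bromo-2-(2,3-dibromo-4,5-dimethoxybenzyl)-4,5-dimethoxybenzaldehyde | O=Cc1cc(OC)c(OC)c(Br)c1Cc1cc(OC)c(OC)c(Br)c1Br
F5 | step 9 | 3-bromo-2-(2,3-dibromo-4,5-dihydroxybenzyl)-4,5-dihydroxybenzaldehyde | O=Cc1cc(O)c(O)c(Br)c1Cc1cc(O)c(O)c(Br)c1Br
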